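**The task.** I have one run. The flask repeats the maple run with half the catalyst.

common to all: starting material 1.5 M
- maple: catalyst 4.4 mM; run made earlier
- flask: catalyst 2.2 mM; time 15 d

maple run (percent of the starting material charged)

| time / d | target / % | isomer of the product / % |
|---|---|---|
| 0.333 | 24.7 | 63.5 |
| 0.625 | 18.9 | 69.2 |
| 1.25 | 17.4 | 71.8 |
| 2.50 | 17.1 | 72.3 |
| 5.00 | 17.0 | 71.9 |

(scatter of a reading: 0.3 percentage points)

- share of target in target plus isomer of the product at 12 min
- share of target in target plus isomer of the product at 8.0 h
- share of target in target plus isomer of the product at 15 d
- which of target and isomer of the product there is more of at 15 d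

- reactions considered so far: target <-> isomer of the product; starting material + catalyst <-> target + catalyst; isomer of the product + catalyst <-> starting material + catalyst
- no earlier run changes the charge of catalyst; that part of a forecast is a guess

**The puzzle.** In the maple run, target plus isomer of the product goes from 88.2% at 0.333 d to 88.9% at 5.00 d, so starting material stays flat. Yet the share of target in that sum falls from 28.0% to 19.1%.

**My reckoning.** A flat amount can mean that inflow matches outflow: target can feed starting material while starting material feeds isomer of the product, and both steps use catalyst. I guess that this route carries the fall, since no earlier run varies c(catalyst). If c(catalyst) stays constant, the excess of the share over 19.1% decays in pseudo-first-order fashion, at a rate proportional to c(catalyst). With 21.5% as the second share, the catalyst clock, the decay constant of that excess at the maple charge, is 4.58 d⁻¹. So 8.0 h in the flask counts like 4.00 h of the maple run, which gives 38.2%. Likewise 15 d counts like 7.50 d, later than the last maple reading, so I expect 19.1% there. At 12 min I give no number, since that time counts as earlier than the first reading.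

**The forecast.** It gives 58%, 35% and 19.1%, with isomer of the product ahead. Its 12 min value rests on this: “the share should stay near that split whatever the catalyst charge”. Its 8.0 h value lies below mine.

**The result.** The flask gives 46.1%, 35.0% and 19.1%, with isomer of the product ahead.

    target ⇌ isomer of the product (K = 4.23, k = 1.13 × 10⁻⁶ s⁻¹)
    starting material + catalyst ⇌ target + catalyst, rate k2*[starting material]*[catalyst] forward; the back reaction follows from the equilibrium constant (K = 1.54, k = 0.0250 M⁻¹ s⁻¹)
    isomer of the product + catalyst ⇌ starting material + catalyst, rate k3*[catalyst]*[isomer of the product] forward; the back reaction follows from the equilibrium constant (k = 0.00444 M⁻¹ s⁻¹)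

My clock stands 3.2 percentage points high at 8.0 h; for a neighbouring flask with 8.80 mM of catalyst it gives 21.0% at 8.0 h, against the simulated 21.4%. In the flask, target peaks at 30.8% at 0.225 d. Then, with catalyst at 100% at 1.50 d, the catalysed exchange through starting material runs faster than the direct step, and target reaches 17.0% at 15.0 d.

The earlier runs and the new flask were generated by integration for an exercise; the scatter is artificial.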